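The rate constants are made up.

5 questions stood before me, a choice among 4 flasks and the target in each, and I reckoned them with one time constant.

    substrate → intermediate (k1 = 0.0068 s⁻¹, Ea1 = 83.0 kJ mol⁻¹)
    intermediate ⇌ target (K2 = 1.8, k2 = 0.028 s⁻¹, Ea2 = 84.0 kJ mol⁻¹, ΔH2 = −60.0 kJ mol⁻¹)
    intermediate ⇌ isomer of the product (K3 = 3.1, k3 = 0.0045 s⁻¹, Ea3 = 91.0 kJ mol⁻¹, ΔH3 = −56.0 kJ mol⁻¹)
    substrate ⇌ dormant form (K4 = 26, k4 = 0.0012 s⁻¹, Ea4 = 77.0 kJ mol⁻¹, ΔH4 = 20.0 kJ mol⁻¹)
    2 substrate → homo dimer (k5 = 0.0041 M⁻¹ s⁻¹, Ea5 = 57.0 kJ mol⁻¹)
    intermediate → side product (k6 = 8.2 × 10⁻⁴ s⁻¹, Ea6 = 95.0 kJ mol⁻¹)
    (constants at 20 °C)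

| setting | elm | oak | birch | maple |
|---|---|---|---|---|
| substrate | 1.5 M | 1.5 M | 1.5 M | 1.5 M |
| temperature | 5 °C | −10 °C | 20 °C |  |
| time | 1.0 h | 1.0 h | 1.0 h | 1.0 h |
| remark |  |  |  | at −10 °C until 20 min, from then on at 20 °C |

* the best flask by amount of target, in percent of the substrate charged; "all alike" if 1.5 percentage points covers them all (elm / oak / birch / maple / all alike)
* amount of target at the end, in percent of the substrate charged, elm
* amount of target at the end, in percent of the substrate charged, oak
* amount of target at the end, in percent of the substrate charged, birch
* amount of target at the end, in percent of the substrate charged, maple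

- in percentages every species weighs as the substrate in it: one homo dimer counts as two
- a step written with two of one species runs at k times the square of its concentration and takes two of it each time
- at 20 °C the constants are as listed, elsewhere as the activation energies and enthalpies make them

**Main step.** I began with the step from substrate to intermediate by itself. At 5 °C, in elm, its constant came to 0.0650 min⁻¹, so the substrate emptied with a time constant of 0.256 h. In birch that time was 2.45 min, and in oak it was 1.98 h, longer than the 1.0 h of reading, so I expected oak to be caught unfinished.

**Side exits.** Next I added the homo dimer and the dormant form, neglecting the dormant form's return. In elm the constants became 0.00116 M⁻¹ s⁻¹ for the dimer and 0.0131 min⁻¹ for the dormant form. Let r be twice the dimer constant times the charge, over the sum of the two first-order constants; here r was 2.68. Integrating the substrate's loss gives ln(1 + r)/r as the share leaving by first-order steps. Splitting that share by the constants left 40.5% of the charge entering the pool of intermediate, target and isomer.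

**Settling time.** The exchange between intermediate and target ran with a time constant near 0.0636 h, so I froze their ratio at the equilibrium constant Kt, which is 6.79 in elm. With that ratio frozen, the pair of target and intermediate leaks to the isomer at ki/(1 + Kt), where ki is the rate constant from intermediate to isomer, and the isomer returns at ki/Ki, with Ki its equilibrium constant. In elm ki was 0.0361 min⁻¹ and Ki was 10.7. The settling time τ, the reciprocal of ki/(1 + Kt) + ki/Ki, was 2.08 h. Once filled, a flask of this scheme read well before τ is under kinetic control among these three; read well after it, it is under thermodynamic control among them, with the target's share of the pool at φ = Kt/(1 + Kt + Ki).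

**My reckoning.** Elm filled before its reading and was read before settling. I let its target share relax from Kt/(1 + Kt) towards φ, which is 36.7%, and this estimate gave 27.5% of the charge. Birch's τ came to 5.45 min, so I put its share at φ. I took its pool, 51.5% of the charge, to drain to side product with a time constant of 2.00 h, and this estimate gave 9.52%. Maple spent its last 40.0 min warm, well beyond birch's τ, so I ranked it beside birch and, expecting oak to be unfinished, put elm first.

**The result.** The forecast chose elm as “the compromise”, with 24.4% there (22% to 27%), 12.2% in oak, 9.5% in birch and 8.2% in maple. The simulation gave elm as best, with 25.6% there, 12.0% in oak, 9.23% in birch and 7.99% in maple, so my elm figure stood 1.9 percentage points high.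

**The leak.** Birch's τ was far shorter than elm's, and the leak in it runs through the way back from target to intermediate. The birch run with that way back removed ended at 51.0% of target instead of 9.23%, the largest single effect tested there.

**Elm, later.** For elm read at 2.5 h, I took the pool of 38.7% standing at 1.0 h and relaxed the target towards φ with the same τ, which gave 19.8%. The simulation read 19.5%.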